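## Structural features

Olivil monoacetate is a 2,3,4-trisubstituted tetrahydrofuran (ring atoms O1, C2, C3, C4, C5). C2 carries a 4-hydroxy-3-methoxyphenyl group, C3 an acetoxymethyl group (carbon C9), and C4 both a free tertiary hydroxyl and a 4-hydroxy-3-methoxybenzyl group (benzylic carbon C7′); C5 is an unsubstituted OCH2. The three stereocentres C2 (S), C3 (R) and C4 (S) are contiguous: the C2 aryl is trans to C9, C9 and C7′ lie on the same face, and the tertiary hydroxyl therefore shares the face of the C2 aryl. The fragile points are the C2–O1 bond (a cyclic benzylic ether activated by a para oxygen, open to acid ionisation and to hydrogenolysis), the two free phenols, and the primary acetate, which must sit on one of four hydroxyls and can migrate or hydrolyse under base. The real difficulty is the fully substituted carbinol C4 next to C3: two adjacent centres, one quaternary, must be set relative to C2, and the C9 oxygen must end up distinguished from the other hydroxyls. The key step exploits the fact that C3 and C4 each bear one carbon substituent on the same face and that C4 is oxygenated. A silyl enol ether C3=C4 in a 2,5-dihydrofuran can therefore take up a two-carbon ketene unit C9–C7′ across the face anti to the C2 aryl, as a fused cyclobutanone. The surplus C9–C7′ bond is later cut by oxygen insertion, which leaves C9 at the carboxyl level and C7′ as a benzylic C–O that is finally reduced to CH2.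

## Logic of the disconnections

**15 from 14.** Backwards, the two phenolic hydrogens become benzyl groups and one hydrogen on C7′ becomes an acetoxy group. Forwards, two ArO–CH2Ph bonds and the C7′–OAc bond are cut in one hydrogenolysis. The cut is placed last so that 15 is released under neutral conditions, and the C7′ oxygen is carried as an acetate because that is the most easily hydrogenolysed benzylic C–O in the molecule. The gain is that three unmasking operations collapse into one. The demand is that these bonds cleave before the C2–O1 ring bond.

**14 from 13.** The two acetyl–oxygen bonds on C9 and C7′ are cut. Acetylating both hydroxyls removes any need to tell the primary from the secondary one. The demand is only that the hindered tertiary C4 hydroxyl stays free.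

**13 from 12.** Backwards, the C9 and C7′ oxygens are tied together through a C9 carbonyl (acyl C9–O bond, C9 at the acid level). This returns a bicyclic compound in which C9 and C7′ are still joined through one oxygen. The forward step is a plain hydride reduction that must not touch C2 or C3.

**12 from 11.** The O–Si bond on the C4 oxygen is cut. Removal is placed before the reduction so that no alkoxide is ever formed next to a silyl ether (1,4-silyl migration) and so that no acidic fluoride treatment is needed once the phenols are free. The forward step must not cause β-elimination in the β-oxy carbonyl array.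

**11 from 10.** Backwards, the oxygen between C9 and C7′ is taken out and the C9–C7′ bond restored. This reveals a four-membered ketone, the retron of a ketene cycloaddition. The forward oxygen insertion must occur on the C7′ side of the carbonyl, with retention at the migrating carbon.

**10 from 6 and 9.** The bonds C3–C9 and C4–C7′ are cut together. This separates the two aryl-bearing halves and reduces three contiguous stereocentres to the single centre C2 of 6. The forward step must be regioselective (C3 to the ketene carbonyl carbon), suprafacial on the ring alkene (cis fusion) and face-selective (anti to the C2 aryl). The β-oxy ketone must also survive, which is why the C4 oxygen stays silylated.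

**9 from 8, and 8 from 7.** The ketene C=C comes from loss of HCl across the Cα–H and C–Cl bonds of 8, and the C–Cl bond of 8 from the acid 7. The demand is that 9 is generated slowly in the presence of 6, since it dimerises.

**6 from 4 (through 5).** The O–Si bond is cut and the C3=C4 double bond returned to a C4 carbonyl with a C3 methylene. The forward step must enolise toward C3, not toward the oxygen-bearing C5.

**4 from 3.** The O1–C5 bond is cut and the C4 carbonyl oxygen removed, which leads back to an acyclic alkynol. The forward step must oxidise the alkyne and close the ring without ionising the benzylic carbinol.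

**3 from 1 and 2.** The C2–C3 bond is cut. This is the only step that introduces absolute configuration; it must deliver the three-carbon unit to the Si face of 1.

## Other disconnections considered

**Alternative 1:** The cut is the C3–C4 bond, which also opens the ring. It leads to the acyclic ether A1, in which O1 links the benzylic carbon C2 to an aryl-propargyl unit C5–C4≡C7′ and C3–C9 is a terminal oxirane. Forwards, Cp2TiCl (trivalent titanium, formed from Cp2TiCl2 and Zn) would open the oxirane homolytically to the secondary radical at C3. This radical would add 5-exo-dig to the alkyne to give A2, the 2,3-trans 4-benzylidene tetrahydrofuran with a free C9 hydroxyl.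
- In favour: A1 is assembled by a simple etherification of two aryl-bearing pieces. A2 contains no surplus bond and already has the C9 hydroxyl free for acetylation. The radical conditions are mild toward benzyl ethers.
- Against: C4 is not set in the key step. The exocyclic alkene of A2 would still need oxygen at C4 on the face syn to the C2 aryl and anti to C9, followed by reduction of the benzylic C7′–O bond. The neighbouring C9 hydroxyl would direct a metal-catalysed epoxidation to the wrong face, so the outcome would rest on steric bias alone. The 2,3-trans relationship depends on a conformational preference in an open-chain radical, not on an enforced geometry.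
- Comparison: on structure, Alternative 1 is better, since it makes no sacrificial bond and no redox detour at C9. On mechanism, the chosen plan is stronger, because it fixes C3 and C4 in one suprafacial event controlled by a single element. On step count the two are about equal.

**Alternative 2:** The cuts are C2–C3 and C4–C5. The substrate is A3, a 2-aryl-1,3-dioxolane that joins 1 to an (E)-trisubstituted allylic 1,2-diol unit containing C5, C4, C7′, C3 and C9. Forwards, SnCl4 would open the acetal to an oxocarbenium centre at C2. The alkene would attack it through a chair to form C2–C3 in a six-membered ring, and the resulting tertiary cation at C4 would be quenched by a 1,2-shift of C5. This contracts the ring to the tetrahydrofuran A4, which bears a formyl group on C4.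
- In favour: all three ring centres, including the quaternary carbon, would be set in one step under chair control. With the (E)-alkene the chair places the C2 aryl and C9 equatorial (2,3-trans), and the ring contraction brings C5 to the face of C4 that leaves C7′ cis to C9, which is the arrangement needed. Every centre set would be kept, so on stereocentres retained per key step it is better than the chosen plan, which erases C7′.
- Against: C4 ends up bearing a carbon (CHO) where the target has oxygen. That carbon must be excised with retention (oxidation of the aldehyde to the formate and hydrolysis), in competition with oxidation to the acid and in the presence of electron-rich arenes. The carbinol stereocentre of A3 (drawn R, as the chair with the stannyl alkoxide equatorial requires) is consumed, and the geometrically pure trisubstituted alkene costs several steps.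
- Comparison: both plans carry a sacrificial element. Here the surplus C9–C7′ bond is turned into the oxidation pattern the target needs, whereas the surplus formyl carbon in A4 is lost entirely. On stereochemical reliability the two are equal. On step count the chosen plan should be shorter.

**Alternative 3:** The cuts are C4–O and O1–C5. They lead to the acyclic homoallylic alcohol A5, which has C2 and C3 as in the target and a 1,1-disubstituted alkene C4=C5 bearing the C7′ benzyl group. Forwards, VO(acac)2 and t-BuOOH would epoxidise the alkene under direction of the C2 hydroxyl. The same hydroxyl would then open the oxirane at its CH2 end to close the ring and give A6, the silyl-protected triad with the tertiary hydroxyl already free.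
- In favour: A6 has every carbon at its final oxidation level and is three routine operations from the target (desilylation, acetylation, debenzylation). On redox economy and on the number of steps after the key step it is better than the chosen plan.
- Against: the C4 configuration would depend on 1,3- and 1,2-induction in an open-chain epoxidation directed by a homoallylic hydroxyl, which is less ordered than the allylic case. The ring closure is a 5-endo opening of a 2,2-disubstituted oxirane at CH2. It competes with 4-exo attack and with Lewis-acid opening at the tertiary carbon, which leads to rearrangement. A5 itself needs an anti C2/C3 relationship set by reagent control.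
- Comparison: on structure and step count Alternative 3 is the better plan. On mechanism the chosen plan is safer, because the C4 configuration is locked by a cis ring fusion and a single shielding group and does not depend on acyclic induction.

Key step: step 5

Remarks on the chemistry (assumptions and corrections):
- Locants O1, C2–C5, C9 and C7′ refer to the target throughout, and systematic names use their own numbering.
- By bicyclo nomenclature cycloadduct 10 is a 3-oxabicyclo[3.2.0]heptan-6-one: the ring oxygen lies between two non-bridgehead carbons, so a 2-oxa locant would be wrong.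
- The pinacol ester 2 does not exchange its diol for a tartrate, so asymmetric induction in step 1 is assigned to a chiral phosphoric acid.
- The sense of induction in step 1 is assumed to follow the allylboration of aryl aldehydes under the same catalyst and is to be checked on the first batch.
- The acid 7 is taken as a commercial compound; otherwise one O-benzylation of homovanillic acid precedes step 4.
- C7 of 10 is drawn with the aryl on the concave face. This centre is epimerisable and is erased in step 10.
- The C7′ oxygen is removed as its acetate, not as the free alcohol, and the silyl group is taken off at the lactone stage, for the reasons given in the logic section.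

## Route

Step 1
Reactants: 1 4-(benzyloxy)-3-methoxybenzaldehyde; 2 allenylboronic acid pinacol ester
Product: 3 (S)-1-[4-(benzyloxy)-3-methoxyphenyl]but-3-yn-1-ol
Conditions: (S)-3,3′-bis(2,4,6-triisopropylphenyl)-1,1′-binaphthyl-2,2′-diyl hydrogen phosphate (10 mol %), 4 Å molecular sieves, toluene, −20 °C; aqueous work-up
Reagents that add atoms: none
Why: Chiral phosphoric acid-catalysed propargylboration (SE2′ through a closed six-membered transition state, the acid hydrogen-bonded to a boronate oxygen), which uses the pinacol ester as such; the (S)-acid should expose the Si face of 1 and give the (S)-carbinol, the future C2.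

Step 2
Reactants: 3 (S)-1-[4-(benzyloxy)-3-methoxyphenyl]but-3-yn-1-ol
Product: 4 (5S)-5-[4-(benzyloxy)-3-methoxyphenyl]oxolan-3-one
Conditions: Ph3PAuNTf2 (5 mol %), 8-methylquinoline N-oxide (1.5 equiv), 1,2-dichloroethane, rt
Reagents that add atoms: 8-methylquinoline N-oxide, Cc1cccc2ccc[n+]([O-])c12
Why: Gold-catalysed oxidative cyclisation of a homopropargylic alcohol: the N-oxide oxidises the activated terminal alkyne at its internal carbon and the tethered hydroxyl inserts into the catalyst-bound α-oxo carbene at the terminal carbon, forming the C4 carbonyl and the O1–C5 bond. The carbinol centre is not touched, and the hindered quinoline by-product lets the reaction run without added acid, which protects the electron-rich benzylic alcohol from ionisation.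

Step 3
Reactants: 4 (5S)-5-[4-(benzyloxy)-3-methoxyphenyl]oxolan-3-one
Product: 6 (2S)-2-[4-(benzyloxy)-3-methoxyphenyl]-4-[(tert-butyldimethylsilyl)oxy]-2,5-dihydrofuran, via lithium enolate 5 (not isolated)
Conditions: LiN(i-Pr)2 (1.1 equiv), THF, −78 °C (4 added to the base); then TBSCl, DMPU, −78 → −20 °C
Reagents that add atoms: tert-butyldimethylsilyl chloride, CC(C)(C)[Si](C)(C)Cl
Why: Kinetic enolate formation and O-silylation: the amide base should deprotonate C3, the methylene without oxygen, because deprotonation next to the ring oxygen is slowed by lone-pair repulsion, and inverse addition at −78 °C prevents equilibration. Loss of the ring oxygen from enolate 5 is stereoelectronically poor (the C2–O1 bond lies near the enolate plane), and C2 is not involved.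

Step 4
Reactants: 7 2-[4-(benzyloxy)-3-methoxyphenyl]acetic acid
Product: 8 2-[4-(benzyloxy)-3-methoxyphenyl]acetyl chloride
Conditions: (COCl)2 (1.2 equiv), N,N-dimethylformamide (cat.), CH2Cl2, 0 °C → rt; evaporation, used crude
Reagents that add atoms: oxalyl chloride, O=C(Cl)C(=O)Cl
Why: Acid chloride formation through the chloroiminium (Vilsmeier-type) catalyst under neutral conditions that leave the benzyl ether intact.

Step 5
Reactants: 6 (2S)-2-[4-(benzyloxy)-3-methoxyphenyl]-4-[(tert-butyldimethylsilyl)oxy]-2,5-dihydrofuran; 8 2-[4-(benzyloxy)-3-methoxyphenyl]acetyl chloride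
Product: 10 (1S,4S,5R,7S)-4,7-bis[4-(benzyloxy)-3-methoxyphenyl]-1-[(tert-butyldimethylsilyl)oxy]-3-oxabicyclo[3.2.0]heptan-6-one, via [4-(benzyloxy)-3-methoxyphenyl]ketene 9 (not isolated)
Conditions: 8 (2.5 equiv, added over 6 h), Et3N (3 equiv), CH2Cl2, 40 °C
Reagents that add atoms: none
Why: Et3N dehydrochlorinates 8 to the arylketene 9, which adds to the silyl enol ether through the orthogonal, asynchronous [2+2] transition state typical of ketenes (formally π2s on the enol ether, π2a on the ketene). The nucleophilic β-carbon of the enol ether (C3) bonds to the ketene carbonyl carbon (C9) and the developing silyloxocarbenium carbon (C4) is captured by the ketene terminus (C7′), so the regiochemistry follows the polarity of both partners. The closest known reaction type is the ketene–enol ether or silyl enol ether cycloaddition that gives 3-alkoxy- or 3-silyloxycyclobutanones. The cyclobutanone is the only ring closed; in stepwise terms it closes by 4-exo-trig collapse of the ketene-derived enolate carbon onto C4, and since both bonds form on one face of the ring alkene the fusion is necessarily cis. C3 and C4 are set together, with C9 and C7′ anti to the C2 aryl, which shields the other face of the flat dihydrofuran next to the first-formed bond and is the single control element for both centres. C7′ is set by the ketene approaching with its hydrogen toward the ring, which should leave its aryl on the concave face; this centre is epimerisable and is erased in step 10. The step needs facial selectivity (from the C2 aryl), regioselectivity (from the enol ether polarity) and preference for cycloaddition over ketene dimerisation (from slow addition of an excess of 8); the TBS group keeps the β-oxy ketone from retro-aldol opening.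

Step 6
Reactants: 10 (1S,4S,5R,7S)-4,7-bis[4-(benzyloxy)-3-methoxyphenyl]-1-[(tert-butyldimethylsilyl)oxy]-3-oxabicyclo[3.2.0]heptan-6-one
Product: 11 (1R,4S,5S,8S)-4,8-bis[4-(benzyloxy)-3-methoxyphenyl]-5-[(tert-butyldimethylsilyl)oxy]-3,7-dioxabicyclo[3.3.0]octan-2-one
Conditions: mCPBA (1.3 equiv), NaHCO3, CH2Cl2, 0 °C
Reagents that add atoms: 3-chloroperoxybenzoic acid, O=C(OO)c1cccc(Cl)c1
Why: Baeyer–Villiger oxidation of a strained cyclobutanone: C7′, the benzylic carbon with the electron-rich aryl, should migrate in preference to C3, which is deactivated by two β-oxygens, and migration proceeds with retention. Bicarbonate buffering at 0 °C should leave the silyl ether and the arenes untouched.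

Step 7
Reactants: 11 (1R,4S,5S,8S)-4,8-bis[4-(benzyloxy)-3-methoxyphenyl]-5-[(tert-butyldimethylsilyl)oxy]-3,7-dioxabicyclo[3.3.0]octan-2-one
Product: 12 (1R,4S,5S,8S)-4,8-bis[4-(benzyloxy)-3-methoxyphenyl]-5-hydroxy-3,7-dioxabicyclo[3.3.0]octan-2-one
Conditions: HF·pyridine, pyridine, THF, 0 °C → rt
Reagents that add atoms: none
Why: Fluoride cleavage of the tertiary silyl ether under buffered, weakly acidic conditions that avoid E1cB loss of the β-oxygen from the lactone. It is done at this stage so that no alkoxide is later formed next to a silyl ether and the final step can be neutral.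

Step 8
Reactants: 12 (1R,4S,5S,8S)-4,8-bis[4-(benzyloxy)-3-methoxyphenyl]-5-hydroxy-3,7-dioxabicyclo[3.3.0]octan-2-one
Product: 13 (3S,4R,5S)-5-[4-(benzyloxy)-3-methoxyphenyl]-3-{(S)-[4-(benzyloxy)-3-methoxyphenyl](hydroxy)methyl}-4-(hydroxymethyl)oxolan-3-ol
Conditions: LiAlH4 (3 equiv), THF, 0 °C → rt; aqueous potassium sodium tartrate work-up
Reagents that add atoms: none
Why: Hydride reduction of the lactone to the primary alcohol at C9 and the secondary benzylic alcohol at C7′; no stereocentre is affected.

Step 9
Reactants: 13 (3S,4R,5S)-5-[4-(benzyloxy)-3-methoxyphenyl]-3-{(S)-[4-(benzyloxy)-3-methoxyphenyl](hydroxy)methyl}-4-(hydroxymethyl)oxolan-3-ol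
Product: 14 (S)-{(3S,4R,5S)-4-(acetoxymethyl)-5-[4-(benzyloxy)-3-methoxyphenyl]-3-hydroxyoxolan-3-yl}[4-(benzyloxy)-3-methoxyphenyl]methyl acetate
Conditions: Ac2O (2.5 equiv), pyridine, 4-(dimethylamino)pyridine (5 mol %), CH2Cl2, 0 °C
Reagents that add atoms: acetic anhydride, CC(=O)OC(C)=O
Why: Acyl transfer to the primary and the secondary hydroxyl; the tertiary C4 hydroxyl, flanked by two substituted carbons, should not react at 0 °C with a limited amount of anhydride. No discrimination between C9 and C7′ is needed, because the C7′ acetate is the group removed next.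

Step 10
Reactants: 14 (S)-{(3S,4R,5S)-4-(acetoxymethyl)-5-[4-(benzyloxy)-3-methoxyphenyl]-3-hydroxyoxolan-3-yl}[4-(benzyloxy)-3-methoxyphenyl]methyl acetate
Product: 15 olivil monoacetate, [(2S,3R,4S)-4-hydroxy-4-(4-hydroxy-3-methoxybenzyl)-2-(4-hydroxy-3-methoxyphenyl)oxolan-3-yl]methyl acetate
Conditions: H2 (1 atm), 10% Pd/C, EtOAc, rt; stopped when 14 is consumed
Reagents that add atoms: none
Why: Catalytic hydrogenolysis: the two aryl benzyl ethers and the secondary benzylic acetate (the best leaving group on a benzylic carbon here) should cleave before the cyclic C2–O1 ether, and the C9 acetate and the tertiary alcohol are not benzylic. C7′ becomes CH2, which removes its stereocentre.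

## Compound list

1 | 4-(benzyloxy)-3-methoxybenzaldehyde | COc1cc(C=O)ccc1OCc1ccccc1 | starting material
2 | allenylboronic acid pinacol ester | C=C=CB1OC(C)(C)C(C)(C)O1 | starting material
3 | (S)-1-[4-(benzyloxy)-3-methoxyphenyl]but-3-yn-1-ol | C#CC[C@H](O)c1ccc(OCc2ccccc2)c(OC)c1 | intermediate
4 | (5S)-5-[4-(benzyloxy)-3-methoxyphenyl]oxolan-3-one | O=C1C[C@@H](c2ccc(OCc3ccccc3)c(OC)c2)OC1 | intermediate
5 | lithium enolate of 4 toward C3 (formed in the flask) | [Li]OC1=C[C@@H](c2ccc(OCc3ccccc3)c(OC)c2)OC1 | intermediate
6 | (2S)-2-[4-(benzyloxy)-3-methoxyphenyl]-4-[(tert-butyldimethylsilyl)oxy]-2,5-dihydrofuran | CC(C)(C)[Si](C)(C)OC1=C[C@@H](c2ccc(OCc3ccccc3)c(OC)c2)OC1 | intermediate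
7 | 2-[4-(benzyloxy)-3-methoxyphenyl]acetic acid | COc1cc(CC(=O)O)ccc1OCc1ccccc1 | starting material
8 | 2-[4-(benzyloxy)-3-methoxyphenyl]acetyl chloride | COc1cc(CC(=O)Cl)ccc1OCc1ccccc1 | intermediate
9 | [4-(benzyloxy)-3-methoxyphenyl]ketene (formed in the flask) | O=C=Cc1ccc(OCc2ccccc2)c(OC)c1 | intermediate
10 | (1S,4S,5R,7S)-4,7-bis[4-(benzyloxy)-3-methoxyphenyl]-1-[(tert-butyldimethylsilyl)oxy]-3-oxabicyclo[3.2.0]heptan-6-one (cis-fused; cyclobutanone anti to the C4 aryl; C7 aryl on the concave face) | O=C1[C@@H]2[C@@H](c3ccc(OCc4ccccc4)c(OC)c3)OC[C@]2(O[Si](C)(C)C(C)(C)C)[C@@H]1c1ccc(OCc2ccccc2)c(OC)c1 | intermediate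
11 | (1R,4S,5S,8S)-4,8-bis[4-(benzyloxy)-3-methoxyphenyl]-5-[(tert-butyldimethylsilyl)oxy]-3,7-dioxabicyclo[3.3.0]octan-2-one | O=C1[C@@H]2[C@@H](c3ccc(OCc4ccccc4)c(OC)c3)OC[C@]2(O[Si](C)(C)C(C)(C)C)[C@@H](O1)c1ccc(OCc2ccccc2)c(OC)c1 | intermediate
12 | (1R,4S,5S,8S)-4,8-bis[4-(benzyloxy)-3-methoxyphenyl]-5-hydroxy-3,7-dioxabicyclo[3.3.0]octan-2-one | O=C1[C@@H]2[C@@H](c3ccc(OCc4ccccc4)c(OC)c3)OC[C@]2(O)[C@@H](O1)c1ccc(OCc2ccccc2)c(OC)c1 | intermediate
13 | (3S,4R,5S)-5-[4-(benzyloxy)-3-methoxyphenyl]-3-{(S)-[4-(benzyloxy)-3-methoxyphenyl](hydroxy)methyl}-4-(hydroxymethyl)oxolan-3-ol | OC[C@@H]1[C@@H](c2ccc(OCc3ccccc3)c(OC)c2)OC[C@]1(O)[C@@H](O)c1ccc(OCc2ccccc2)c(OC)c1 | intermediate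
14 | (S)-{(3S,4R,5S)-4-(acetoxymethyl)-5-[4-(benzyloxy)-3-methoxyphenyl]-3-hydroxyoxolan-3-yl}[4-(benzyloxy)-3-methoxyphenyl]methyl acetate | CC(=O)OC[C@@H]1[C@@H](c2ccc(OCc3ccccc3)c(OC)c2)OC[C@]1(O)[C@@H](OC(C)=O)c1ccc(OCc2ccccc2)c(OC)c1 | intermediate
15 | olivil monoacetate, [(2S,3R,4S)-4-hydroxy-4-(4-hydroxy-3-methoxybenzyl)-2-(4-hydroxy-3-methoxyphenyl)oxolan-3-yl]methyl acetate | COc1cc(C[C@@]2(O)CO[C@H](c3ccc(O)c(OC)c3)[C@H]2COC(C)=O)ccc1O | target

## Step count and least certain steps

Total step count: 10. Longest linear sequence: 9 steps (steps 1, 2, 3, 5, 6, 7, 8, 9, 10); step 4 is a one-step branch.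

**Step 5 (key step).** The most likely failure is dimerisation or oligomerisation of the electron-rich arylketene outrunning its addition to a hindered, trisubstituted silyl enol ether. Next in likelihood are collapse of the polar intermediate by silyl transfer to an open-chain acylation product, and amine-induced β-elimination or retro-aldol opening of the adduct through its acidic C7 hydrogen. The fallback keeps the disconnection but uses a more electrophilic ketene with no acidic C7 hydrogen in the adduct. It sets out from 8 and 6. α-Chlorination of 8 (N-chlorosuccinimide, catalytic HCl, SOCl2, 70 °C) gives 2-[4-(benzyloxy)-3-methoxyphenyl]-2-chloroacetyl chloride F1. Slow addition of F1 to 6 and Et3N generates [4-(benzyloxy)-3-methoxyphenyl](chloro)ketene F2, which should add with the same regio- and facial sense to give the 7-chloro cycloadduct F3. Radical dechlorination (Bu3SnH, azobisisobutyronitrile, toluene, 80 °C) comes back to 10; its C7 epimer would serve equally in step 6.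

**Step 3.** Proton removal may occur at C5, the oxygen-bearing methylene, or the enolate may equilibrate before silylation; either gives the isomeric 4,5-dihydrofuran enol ether. Loss of the ring oxygen from the enolate would open the ring. The fallback fixes the position of the double bond by construction; it sets out from 1 and comes back at 6. Vinyl transfer to 1 from (CH2=CH)2Zn, catalysed by the enantiomer of 3-exo-(dimethylamino)isoborneol that delivers to the Si face, gives (S)-1-[4-(benzyloxy)-3-methoxyphenyl]prop-2-en-1-ol F4. O-Alkylation (NaH, THF, 0 °C) with 3-bromo-2-[(tert-butyldimethylsilyl)oxy]prop-1-ene gives the diene tert-butyl{[3-({(1S)-1-[4-(benzyloxy)-3-methoxyphenyl]prop-2-en-1-yl}oxy)prop-1-en-2-yl]oxy}dimethylsilane F5. Ring-closing metathesis with the second-generation Grubbs catalyst, (H2IMes)(PCy3)Cl2Ru=CHPh, in toluene closes C3=C4 and gives 6.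

**Step 2.** The Lewis-acidic catalyst may ionise the electron-rich benzylic carbinol, with erosion of configuration, the quinoline may inhibit the catalyst, or the carbene may be oxidised a second time before the hydroxyl captures it. The fallback avoids carbenes and oxidants at the alkyne stage; it sets out from 3 and comes back at 4. Cycloisomerisation through a molybdenum vinylidene (Mo(CO)6, Et3N, Et2O, irradiation) gives (2S)-2-[4-(benzyloxy)-3-methoxyphenyl]-2,3-dihydrofuran F6. Hydroboration–oxidation (BH3·THF; then H2O2, NaOH) places oxygen on C4 and gives (3R,5S)-5-[4-(benzyloxy)-3-methoxyphenyl]oxolan-3-ol F7; the trans isomer is expected, but either epimer serves. Dess–Martin periodinane (NaHCO3, CH2Cl2) then gives 4.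

**Step 10.** The risk is over-reduction. Cleavage of the neopentyl-type C7′ acetate may lag, while hydrogenolysis of the C2–O1 ring bond becomes faster once the para hydroxyl is free. The fallback cleaves the C7′–O bond as a lactone carboxylate and introduces the acetate last; it sets out from 12 and comes back at 15. Hydrogenolysis of 12 (H2, 10% Pd/C, EtOAc–AcOH) opens the benzylic lactone C–O bond and removes the benzyl ethers to give (2S,3R,4S)-4-hydroxy-4-(4-hydroxy-3-methoxybenzyl)-2-(4-hydroxy-3-methoxyphenyl)oxolane-3-carboxylic acid F8. Reduction with BH3·SMe2 in THF gives olivil, (3S,4R,5S)-3-(4-hydroxy-3-methoxybenzyl)-5-(4-hydroxy-3-methoxyphenyl)-4-(hydroxymethyl)oxolan-3-ol F9. Immobilised Candida antarctica lipase B with vinyl acetate in tert-butyl methyl ether should acetylate only the primary aliphatic hydroxyl, leaving the phenols and the tertiary alcohol, to give 15.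

## Further compounds

F1 | step 5 | 2-[4-(benzyloxy)-3-methoxyphenyl]-2-chloroacetyl chloride (racemic) | COc1cc(C(Cl)C(=O)Cl)ccc1OCc1ccccc1
F2 | step 5 | [4-(benzyloxy)-3-methoxyphenyl](chloro)ketene (formed in the flask) | O=C=C(Cl)c1ccc(OCc2ccccc2)c(OC)c1
F3 | step 5 | (1S,4S,5R)-4,7-bis[4-(benzyloxy)-3-methoxyphenyl]-1-[(tert-butyldimethylsilyl)oxy]-7-chloro-3-oxabicyclo[3.2.0]heptan-6-one (C7 configuration immaterial) | O=C1[C@@H]2[C@@H](c3ccc(OCc4ccccc4)c(OC)c3)OC[C@]2(O[Si](C)(C)C(C)(C)C)C1(Cl)c1ccc(OCc2ccccc2)c(OC)c1
F4 | step 3 | (S)-1-[4-(benzyloxy)-3-methoxyphenyl]prop-2-en-1-ol | C=C[C@H](O)c1ccc(OCc2ccccc2)c(OC)c1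
F5 | step 3 | tert-butyl{[3-({(1S)-1-[4-(benzyloxy)-3-methoxyphenyl]prop-2-en-1-yl}oxy)prop-1-en-2-yl]oxy}dimethylsilane | C=C[C@H](OCC(=C)O[Si](C)(C)C(C)(C)C)c1ccc(OCc2ccccc2)c(OC)c1
F6 | step 2 | (2S)-2-[4-(benzyloxy)-3-methoxyphenyl]-2,3-dihydrofuran | C1=CO[C@H](c2ccc(OCc3ccccc3)c(OC)c2)C1
F7 | step 2 | (3R,5S)-5-[4-(benzyloxy)-3-methoxyphenyl]oxolan-3-ol (trans drawn; either C3 epimer serves) | O[C@H]1CO[C@H](c2ccc(OCc3ccccc3)c(OC)c2)C1
F8 | step 10 | (2S,3R,4S)-4-hydroxy-4-(4-hydroxy-3-methoxybenzyl)-2-(4-hydroxy-3-methoxyphenyl)oxolane-3-carboxylic acid | OC(=O)[C@@H]1[C@@H](c2ccc(O)c(OC)c2)OC[C@]1(O)Cc1ccc(O)c(OC)c1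
F9 | step 10 | olivil, (3S,4R,5S)-3-(4-hydroxy-3-methoxybenzyl)-5-(4-hydroxy-3-methoxyphenyl)-4-(hydroxymethyl)oxolan-3-ol | OC[C@@H]1[C@@H](c2ccc(O)c(OC)c2)OC[C@]1(O)Cc1ccc(O)c(OC)c1
A1 | alternative 1 | 2-{(R)-[4-(benzyloxy)-3-methoxyphenyl]({3-[4-(benzyloxy)-3-methoxyphenyl]prop-2-yn-1-yl}oxy)methyl}oxirane (oxirane carbon either configuration) | COc1cc(C#CCO[C@H](c2ccc(OCc3ccccc3)c(OC)c2)C2CO2)ccc1OCc1ccccc1
A2 | alternative 1 | {(2S,3R)-2-[4-(benzyloxy)-3-methoxyphenyl]-4-[(Z)-4-(benzyloxy)-3-methoxybenzylidene]oxolan-3-yl}methanol | COc1cc(/C=C2\CO[C@H](c3ccc(OCc4ccccc4)c(OC)c3)[C@H]2CO)ccc1OCc1ccccc1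
A3 | alternative 2 | (4R)-2-[4-(benzyloxy)-3-methoxyphenyl]-4-{(E)-1-[4-(benzyloxy)-3-methoxyphenyl]-4-[(tert-butyldiphenylsilyl)oxy]but-2-en-2-yl}-1,3-dioxolane (acetal carbon either configuration) | COc1cc(C/C(=C\CO[Si](c2ccccc2)(c2ccccc2)C(C)(C)C)[C@@H]2COC(c3ccc(OCc4ccccc4)c(OC)c3)O2)ccc1OCc1ccccc1
A4 | alternative 2 | (3S,4R,5S)-5-[4-(benzyloxy)-3-methoxyphenyl]-3-[4-(benzyloxy)-3-methoxybenzyl]-4-{[(tert-butyldiphenylsilyl)oxy]methyl}oxolane-3-carbaldehyde | COc1cc(C[C@@]2(C=O)CO[C@H](c3ccc(OCc4ccccc4)c(OC)c3)[C@H]2CO[Si](c2ccccc2)(c2ccccc2)C(C)(C)C)ccc1OCc1ccccc1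
A5 | alternative 3 | (1S,2R)-1-[4-(benzyloxy)-3-methoxyphenyl]-3-[4-(benzyloxy)-3-methoxybenzyl]-2-{[(tert-butyldimethylsilyl)oxy]methyl}but-3-en-1-ol | C=C(Cc1ccc(OCc2ccccc2)c(OC)c1)[C@H](CO[Si](C)(C)C(C)(C)C)[C@H](O)c1ccc(OCc2ccccc2)c(OC)c1
A6 | alternative 3 | (3S,4R,5S)-5-[4-(benzyloxy)-3-methoxyphenyl]-3-[4-(benzyloxy)-3-methoxybenzyl]-4-{[(tert-butyldimethylsilyl)oxy]methyl}oxolan-3-ol | COc1cc(C[C@@]2(O)CO[C@H](c3ccc(OCc4ccccc4)c(OC)c3)[C@H]2CO[Si](C)(C)C(C)(C)C)ccc1OCc1ccccc1
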